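The vessel takes the same charges of Z and Q in blue and green, and you want a quick number, with a hunch that the temperature picks the better flask. Read the charge first.

in all of them: Z 0.010 M
- autumn: Q 7 mM; temperature −31 °C; run made earlier
- dusk: Q 11 mM; temperature −23 °C; run made earlier
- blue: Q 5.00 mM; temperature −35 °C; time 12 h
- green: Q 5.00 mM; temperature −20 °C; time 12 h

| run | time / h | X / % | Z / % |
|---|---|---|---|
| autumn | 0.500 | 56.0 | 44.9 |
| autumn | 0.833 | 61.9 | 38.1 |
| autumn | 1.33 | 66.0 | 33.7 |
| autumn | 2.00 | 66.3 | 34.0 |
| autumn | 3.00 | 69.3 | 32.7 |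
| autumn | 5.00 | 68.4 | 33.1 |
| autumn | 8.00 | 68.4 | 31.8 |
| dusk | 0.250 | 75.9 | 21.8 |
| dusk | 0.500 | 91.1 | 11.6 |
| dusk | 1.00 | 95.5 | 5.1 |
| dusk | 1.50 | 97.5 | 4.0 |
| dusk | 2.00 | 96.6 | 3.4 |
| dusk | 3.00 | 98.0 | 3.0 |
| dusk | 4.00 | 97.1 | 2.3 |

(each reading ± 1 percentage point)



- the best flask by amount of X, in percent of the Z charged; "all alike" if 1.5 percentage points covers them all (blue / green / all alike)
- amount of X at the end, in percent of the Z charged, blue
- amount of X at the end, in percent of the Z charged, green

In both runs X plus Z comes back to about the whole Z charge, so each Z lost becomes one X, and autumn stalls just under its ratio of Q to Z, so one Q goes with it. Blue and green therefore carry 50.0% as their ceiling, Q charged over Z charged, capped at the whole Z charge. Q is the limiting reagent while that ratio stays under 1, and Z is beyond it, which is the crossing. Autumn's ceiling is 70.0%, and its last reading of 68.4% sits 1.6 percentage points under that, against a scatter of 1 point. Dusk, charged at 1.10 equivalents of Q, past the crossing, still shows 2.3% of Z in its last reading, so I read Q as going elsewhere too. I expect that loss to weigh little in blue and green, since Z should stand near 50.0% there, far more than dusk's last reading. So I take autumn's gap off the ceiling and commit to 48.4% for both flasks, and as I expect them to lie within 1.5 points of each other, I name all alike.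

The forecast, reasoning that “Q also dies by a side path”, gives 49.4% (48.3% to 50.2%) for blue and 47% (45% to 48.5%) for green and names blue, where I name neither.

The flasks give 48.5% in blue and 47.7% in green, 0.80 points apart and inside 1.5 points, so the answer is all alike.

    Z + Q → X, rate k1*[Z]^0.5*[Q] (k = 0.0283 M⁻⁰·⁵ s⁻¹, Ea = 38.0 kJ mol⁻¹)
    Q ⇌ G (K = 13.0, k = 3.01 × 10⁻⁴ s⁻¹, Ea = 84.0 kJ mol⁻¹, ΔH = −47.0 kJ mol⁻¹)
    (constants at −20 °C)

Green ends 2.3 points under its ceiling of 50.0%, and G at 12.0 h amounts to 2.29% of the Z charge. Now cut Z to 0.0025 M from green, other charges and time held. Q over Z becomes 2.00, past the crossing, so the ceiling is 100% and Z should run out first. That flask gives 100% of X with 0% of Z left, and Q stands at 3.57% of its own charge, while G holds 46.4% of that charge.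

The earlier runs and the new flask are calculated with made-up constants; the scatter is artificial.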